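**Strategy.** The route rests on cutting ring A away from ring B at quaternary C10. In ring B, C10 (bearing the C14 methyl) is the β-carbon of the C8 ketone and must carry C1 trans to the C5 side chain. A [2+2] photocycloaddition of allene across C9=C10 of a ring B enone forms C10–C1 on the face opposite the C5 arm in one operation, together with a sacrificial C9–C2 bond. Ozonolysis and retro-Claisen opening then leave the C1–C2 acetate arm and the C8 ketone. The precursor is (R)-4-(silyloxymethyl)-3-methylcyclohex-2-enone, with C5 and C4 in place. Ring A is closed later with a dithiane carbon as C3.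

Key step: step 5

Numbering: eudesmane numbers are used for the carbons of all intermediates (ring A = C1–C5 and C10, ring B = C5–C10, C14 = methyl on C10, C15 = methyl on C4); β is the face of the C14 methyl.

The lipase used in step 3 is one that acetylates the (S)-alcohol faster and leaves the (R)-alcohol 6 unreacted.

Step 1
Reactants: 1 ethyl 2-methyl-4-oxocyclohex-2-ene-1-carboxylate (racemic)
Product: 2 ethyl 7-methyl-1,4-dioxaspiro[4.5]dec-7-ene-8-carboxylate
Conditions: ethylene glycol, TsOH·H2O (cat.), benzene, reflux, Dean–Stark trap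
Reagents that add atoms: ethylene glycol, OCCO
Why: Acid-catalysed ketalization masks the ketone and its acidic γ-position before hydride reduction; the double bond should move into conjugation with the ester, which is harmless because C5 is racemic here and is re-formed in step 2.

Step 2
Reactants: 2 ketal ester
Product: 5 rac-4-(hydroxymethyl)-3-methylcyclohex-2-en-1-one, via ketal alcohol 3 (not isolated), via deconjugated enone 4 (not isolated)
Conditions: LiAlH4, Et2O, 0 °C; aqueous NaOH work-up; then 1 M HCl, THF, 0 → 23 °C
Reagents that add atoms: water, O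
Why: LiAlH4 reduces the conjugated ester in the 1,2 sense to the allylic alcohol, and ketal hydrolysis followed by acid-catalysed isomerisation through the dienol moves the double bond to C9=C10 and creates C5 as a racemate.

Step 3
Reactants: 5 racemic hydroxy enone
Product: 6 (R)-4-(hydroxymethyl)-3-methylcyclohex-2-en-1-one
Conditions: lipase (taken from a screening panel so that 6 is left unreacted), vinyl acetate, t-BuOMe, 25 °C, stopped shortly after half conversion; chromatography
Reagents that add atoms: none
Why: Lipase-catalysed kinetic resolution by irreversible transesterification: one enantiomer of the primary alcohol should be acetylated faster, so that the unreacted (R)-alcohol (C5 as in the target) is recovered in high enantiomeric purity once the reaction has passed half conversion.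

Step 4
Reactants: 6 (R)-hydroxy enone
Product: 7 (R)-4-{[(tert-butyldimethylsilyl)oxy]methyl}-3-methylcyclohex-2-en-1-one
Conditions: TBSCl, imidazole, DMF, 0 → 23 °C
Reagents that add atoms: tert-butyldimethylsilyl chloride, CC(C)(C)[Si](C)(C)Cl
Why: Silylation of the primary alcohol gives an ether that is stable to irradiation, ozone, methoxide and hydride and enlarges the C5 arm that will direct the photocycloaddition.

Step 5
Reactants: 7 silyl ether enone; 8 allene
Product: 9 (1S,5R,6S)-5-{[(tert-butyldimethylsilyl)oxy]methyl}-6-methyl-8-methylidenebicyclo[4.2.0]octan-2-one (cis-fused; eudesmane C9, C5, C10)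
Conditions: hν (medium-pressure Hg lamp, uranium-glass filter, λ > 340 nm), allene (excess), THF, −78 °C
Reagents that add atoms: none
Why: Excitation of the enone (n→π*) and intersystem crossing give the twisted triplet, which adds ground-state allene stepwise through a triplet 1,4-biradical that closes after spin inversion. The closest known reaction type is the photoaddition of allene to 3-alkylcyclohex-2-enones, which delivers the head-to-head methylenecyclobutane with the sp2 carbon on the α-carbon. The four-membered ring (C9, C10, C1, C2) is closed by this stepwise [2+2] cycloaddition in the cis-fused mode that is usual for allene. C10 is controlled by the C5 stereocentre: allylic strain with the C10 methyl should turn the CH2OSi arm pseudo-axial so that it screens one face, and C10–C1 should form on the other, trans to C4; C9 follows from the cis ring fusion and is erased in step 6. The step needs head-to-head regiochemistry (allene CH2 on C10, central carbon on C9) and attack anti to the C5 arm; the first should be secured by the polarity of the enone triplet at low temperature, the second by the adjacent C5 substituent. The long-wavelength filter should protect the β,γ-unsaturated ketone product from secondary photoreactions.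

Step 6
Reactants: 9 photoadduct
Product: 11 methyl 2-[(1S,2R)-2-{[(tert-butyldimethylsilyl)oxy]methyl}-1-methyl-5-oxocyclohexyl]acetate, via cyclobutane-1,3-dione 10 (not isolated)
Conditions: O3, CH2Cl2, −78 °C; Me2S, −78 → 23 °C; then NaOMe (0.2 equiv), MeOH, 0 °C
Reagents that add atoms: ozone, [O-][O+]=O; methanol (with catalytic NaOMe), CO
Why: Ozonolysis of the exocyclic methylene gives the strained 2-acylcyclobutanone, and methoxide adds to the cyclobutanone carbonyl (C2) and triggers a retro-Claisen fragmentation that expels the C8 enolate, cutting C9–C2 with relief of ring strain; C9 becomes CH2 and C10 and C5 are untouched.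

Step 7
Reactants: 11 keto ester
Product: 12 methyl 2-[(7S,8R)-8-{[(tert-butyldimethylsilyl)oxy]methyl}-7-methyl-1,4-dioxaspiro[4.5]decan-7-yl]acetate
Conditions: Me3SiOCH2CH2OSiMe3, Me3SiOTf (cat.), CH2Cl2, −78 → −20 °C
Reagents that add atoms: 1,2-bis(trimethylsilyloxy)ethane, C[Si](C)(C)OCCO[Si](C)(C)C
Why: Aprotic ketalization by silyl transfer protects the C8 ketone without cleaving the silyl ether or the ester, so that the organometallic steps 12–15 and the later C3 reduction cannot touch C8.

Step 8
Reactants: 12 ketal ester
Product: 13 2-[(7R,8R)-8-{[(tert-butyldimethylsilyl)oxy]methyl}-7-methyl-1,4-dioxaspiro[4.5]decan-7-yl]ethan-1-ol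
Conditions: LiAlH4, THF, 0 °C; aqueous NaOH work-up
Reagents that add atoms: none
Why: LiAlH4 reduction of the methyl ester gives the primary alcohol at C2; the ketal and the silyl ether are stable to hydride.

Step 9
Reactants: 13 ketal alcohol
Product: 14 tert-butyl{[(7S,8R)-7-(2-chloroethyl)-7-methyl-1,4-dioxaspiro[4.5]decan-8-yl]methoxy}dimethylsilane
Conditions: PPh3, N-chlorosuccinimide, CH2Cl2, 0 → 23 °C
Reagents that add atoms: N-chlorosuccinimide, O=C1CCC(=O)N1Cl
Why: Appel-type chlorination converts the primary alcohol by SN2 into a chloride that is inert in steps 10–14 and serves as the leaving group in step 15.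

Step 10
Reactants: 14 chloride
Product: 15 [(7S,8R)-7-(2-chloroethyl)-7-methyl-1,4-dioxaspiro[4.5]decan-8-yl]methanol
Conditions: Bu4NF, THF, 0 → 23 °C
Reagents that add atoms: none
Why: Fluoride-mediated desilylation frees the C4 alcohol; the primary chloride and the dioxolane are inert to fluoride at this temperature.

Step 11
Reactants: 15 chloro alcohol
Product: 16 (7S,8R)-7-(2-chloroethyl)-7-methyl-1,4-dioxaspiro[4.5]decane-8-carbaldehyde
Conditions: Dess–Martin periodinane, CH2Cl2, 0 → 23 °C
Reagents that add atoms: none
Why: Dess–Martin oxidation gives the aldehyde under non-basic conditions, chosen so that the C5 centre α to the new carbonyl is not epimerised.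

Step 12
Reactants: 16 aldehyde
Product: 17 1-[(7S,8R)-7-(2-chloroethyl)-7-methyl-1,4-dioxaspiro[4.5]decan-8-yl]ethan-1-ol (both carbinol epimers)
Conditions: MeMgBr, THF, −78 → 0 °C
Reagents that add atoms: methylmagnesium bromide, C[Mg]Br
Why: Grignard 1,2-addition to the aldehyde brings in C15 and is far faster than any reaction at the primary chloride; the new carbinol centre forms as a mixture and is removed in step 13.

Step 13
Reactants: 17 secondary alcohol
Product: 18 1-[(7S,8R)-7-(2-chloroethyl)-7-methyl-1,4-dioxaspiro[4.5]decan-8-yl]ethan-1-one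
Conditions: Dess–Martin periodinane, CH2Cl2, 23 °C
Reagents that add atoms: none
Why: Dess–Martin oxidation of the secondary alcohol gives the C4 methyl ketone without base, so the epimerisable C5 centre should be kept.

Step 14
Reactants: 18 methyl ketone; 19 1,3-dithiane
Product: 21 (1S)-1-[(7S,8R)-7-(2-chloroethyl)-7-methyl-1,4-dioxaspiro[4.5]decan-8-yl]-1-(1,3-dithian-2-yl)ethan-1-ol, via 2-lithio-1,3-dithiane 20 (not isolated)
Conditions: 19, n-BuLi, THF, −30 °C; then 18, −78 °C; water quench at −78 °C
Reagents that add atoms: none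
Why: Corey–Seebach addition of the lithiated dithiane (C3) to the methyl ketone under Felkin–Anh control: with quaternary C10 anti to the incoming nucleophile and the small H5 beside its path, C4 should form with the (S) configuration (4α-OH, 4β-CH3 once ring A is closed), while the primary chloride is inert at −78 °C.

Step 15
Reactants: 21 dithiane carbinol
Product: 23 3,3-(propane-1,3-diyldisulfanediyl)-8,8-(ethylenedioxy)-11,12,13-trinoreudesman-4α-ol (5α-H, 4β-CH3, 10β-CH3), via dilithio dianion 22 (not isolated)
Conditions: n-BuLi (2.3 equiv), THF–hexamethylphosphoramide, −40 → 0 °C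
Reagents that add atoms: none
Why: A second lithiation at the dithiane C–H, assisted by the neighbouring lithium alkoxide, gives the O,C-dilithio species, whose carbanion closes ring A by intramolecular Corey–Seebach alkylation (6-exo-tet SN2 at C2); no stereocentre is touched and the ring fusion stays trans.

Step 16
Reactants: 23 spiro dithiane
Product: 24 8,8-(ethylenedioxy)-4α-hydroxy-11,12,13-trinoreudesman-3-one
Conditions: MeI, CaCO3, MeCN–H2O (4:1), 45 °C
Reagents that add atoms: water, O
Why: Hydrolysis of the dithioketal by S-methylation under CaCO3 buffering unmasks the C3 ketone as the α-ketol while the dioxolane at C8 stays on.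

Step 17
Reactants: 24 α-ketol
Product: 26 3β,4α-dihydroxy-11,12,13-trinoreudesman-8-one, via diol ketal 25 (not isolated)
Conditions: NaBH4, MeOH, −20 °C; then 1 M HCl, THF, 23 °C
Reagents that add atoms: water, O
Why: NaBH4 should deliver hydride axially from the α face of the C3 ketone, opposite the axial C4 and C10 methyl groups, to give the equatorial 3β-alcohol trans to the 4α-hydroxyl, and aqueous acid then hydrolyses the dioxolane; with C8 masked during the reduction only C3 is reduced.

Step 18
Reactants: 26 diol ketone
Product: 28 3β,4α,11-trihydroxyeudesman-8-one (C7 epimers), via trilithium enolate 27 (not isolated)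
Conditions: LiN(iPr)2 (3.3 equiv), THF, −78 → −40 °C; acetone, −78 °C
Reagents that add atoms: acetone, CC(C)=O
Why: Directed aldol addition: excess LiN(iPr)2 forms the dialkoxide and then the kinetic C7 enolate (C9 is shielded by quaternary C10), which adds to acetone; the C7 centre formed here is lost in step 19.

Step 19
Reactants: 28 aldol adduct
Product: 29 3β,4α-dihydroxyeudesm-7(11)-en-8-one
Conditions: TsOH·H2O (cat.), benzene, 50 °C
Reagents that add atoms: none
Why: Acid-catalysed dehydration of the β-hydroxy ketone (aldol condensation) should give the conjugated, tetrasubstituted isopropylidene ketone, while the C4 carbinol, deactivated toward ionisation by the vicinal C3 oxygen, should remain.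

Step 20
Reactants: 29 diol enone; 30 angelic acid
Product: 32 3β-angeloyloxy-4α-hydroxyeudesm-7(11)-en-8-one, via mixed anhydride 31 (not isolated)
Conditions: 30, 2,4,6-trichlorobenzoyl chloride, Et3N, toluene, 23 °C; then 29, 80 °C
Reagents that add atoms: none
Why: Yamaguchi-type esterification through the 2,4,6-trichlorobenzoyl mixed anhydride, run without a nucleophilic amine catalyst so that the (Z)-geometry of the angelate is kept; only the secondary equatorial C3 hydroxyl should react, the tertiary C4 hydroxyl being too hindered.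

Step 21
Reactants: 32 angelate enone
Product: 33 3β-angeloyloxy-11-hydroperoxy-4α-hydroxyeudesm-6-en-8-one (3S,4S,5R,10R in eudesmane numbering; CNP0161122.1)
Conditions: O2, hν (visible), tetraphenylporphyrin (cat.), CH2Cl2, 0 °C
Reagents that add atoms: dioxygen, O=O
Why: Schenck ene reaction: singlet oxygen adds to C11 of the s-cis enone and abstracts an allylic hydrogen from C6, the group geminal to the carbonyl on C7 (the usual regiochemistry of α,β-unsaturated ketones), which moves the double bond to C6=C7 and gives the tertiary hydroperoxide; the electron-poor trisubstituted angelate should react far more slowly.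

**Compound list**

1 | ethyl 2-methyl-4-oxocyclohex-2-ene-1-carboxylate (racemic) | CCOC(=O)C1CCC(=O)C=C1C | starting material
2 | ethyl 7-methyl-1,4-dioxaspiro[4.5]dec-7-ene-8-carboxylate | CCOC(=O)C1=C(C)CC2(CC1)OCCO2 | intermediate
3 | (7-methyl-1,4-dioxaspiro[4.5]dec-7-en-8-yl)methanol | OCC1=C(C)CC2(CC1)OCCO2 | intermediate
4 | 4-(hydroxymethyl)-3-methylcyclohex-3-en-1-one | CC1=C(CO)CCC(=O)C1 | intermediate
5 | rac-4-(hydroxymethyl)-3-methylcyclohex-2-en-1-one | CC1=CC(=O)CCC1CO | intermediate
6 | (R)-4-(hydroxymethyl)-3-methylcyclohex-2-en-1-one | CC1=CC(=O)CC[C@H]1CO | intermediate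
7 | (R)-4-{[(tert-butyldimethylsilyl)oxy]methyl}-3-methylcyclohex-2-en-1-one | CC1=CC(=O)CC[C@H]1CO[Si](C)(C)C(C)(C)C | intermediate
8 | allene (propa-1,2-diene) | C=C=C | starting material
9 | (1S,5R,6S)-5-{[(tert-butyldimethylsilyl)oxy]methyl}-6-methyl-8-methylidenebicyclo[4.2.0]octan-2-one | C=C1C[C@]2(C)[C@H]1C(=O)CC[C@H]2CO[Si](C)(C)C(C)(C)C | intermediate
10 | (1S,5R,6S)-5-{[(tert-butyldimethylsilyl)oxy]methyl}-6-methylbicyclo[4.2.0]octane-2,8-dione | O=C1C[C@]2(C)[C@H]1C(=O)CC[C@H]2CO[Si](C)(C)C(C)(C)C | intermediate
11 | methyl 2-[(1S,2R)-2-{[(tert-butyldimethylsilyl)oxy]methyl}-1-methyl-5-oxocyclohexyl]acetate | COC(=O)C[C@]1(C)CC(=O)CC[C@H]1CO[Si](C)(C)C(C)(C)C | intermediate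
12 | methyl 2-[(7S,8R)-8-{[(tert-butyldimethylsilyl)oxy]methyl}-7-methyl-1,4-dioxaspiro[4.5]decan-7-yl]acetate | COC(=O)C[C@]1(C)CC2(OCCO2)CC[C@H]1CO[Si](C)(C)C(C)(C)C | intermediate
13 | 2-[(7R,8R)-8-{[(tert-butyldimethylsilyl)oxy]methyl}-7-methyl-1,4-dioxaspiro[4.5]decan-7-yl]ethan-1-ol | OCC[C@]1(C)CC2(OCCO2)CC[C@H]1CO[Si](C)(C)C(C)(C)C | intermediate
14 | tert-butyl{[(7S,8R)-7-(2-chloroethyl)-7-methyl-1,4-dioxaspiro[4.5]decan-8-yl]methoxy}dimethylsilane | ClCC[C@]1(C)CC2(OCCO2)CC[C@H]1CO[Si](C)(C)C(C)(C)C | intermediate
15 | [(7S,8R)-7-(2-chloroethyl)-7-methyl-1,4-dioxaspiro[4.5]decan-8-yl]methanol | ClCC[C@]1(C)CC2(OCCO2)CC[C@H]1CO | intermediate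
16 | (7S,8R)-7-(2-chloroethyl)-7-methyl-1,4-dioxaspiro[4.5]decane-8-carbaldehyde | ClCC[C@]1(C)CC2(OCCO2)CC[C@H]1C=O | intermediate
17 | 1-[(7S,8R)-7-(2-chloroethyl)-7-methyl-1,4-dioxaspiro[4.5]decan-8-yl]ethan-1-ol (carbinol epimers) | ClCC[C@]1(C)CC2(OCCO2)CC[C@H]1C(C)O | intermediate
18 | 1-[(7S,8R)-7-(2-chloroethyl)-7-methyl-1,4-dioxaspiro[4.5]decan-8-yl]ethan-1-one | ClCC[C@]1(C)CC2(OCCO2)CC[C@H]1C(C)=O | intermediate
19 | 1,3-dithiane | C1CSCSC1 | starting material
20 | 2-lithio-1,3-dithiane | [Li]C1SCCCS1 | intermediate
21 | (1S)-1-[(7S,8R)-7-(2-chloroethyl)-7-methyl-1,4-dioxaspiro[4.5]decan-8-yl]-1-(1,3-dithian-2-yl)ethan-1-ol | ClCC[C@]1(C)CC2(OCCO2)CC[C@H]1[C@](C)(O)C1SCCCS1 | intermediate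
22 | O,C-dilithio derivative of 21 | [Li+].[Li+].ClCC[C@]1(C)CC2(OCCO2)CC[C@H]1[C@](C)([O-])[C-]1SCCCS1 | intermediate
23 | 3,3-(propane-1,3-diyldisulfanediyl)-8,8-(ethylenedioxy)-11,12,13-trinoreudesman-4α-ol | S1CCCSC12CC[C@]3(C)CC4(OCCO4)CC[C@H]3[C@]2(C)O | intermediate
24 | 8,8-(ethylenedioxy)-4α-hydroxy-11,12,13-trinoreudesman-3-one | O=C1CC[C@]2(C)CC3(OCCO3)CC[C@H]2[C@]1(C)O | intermediate
25 | 8,8-(ethylenedioxy)-11,12,13-trinoreudesmane-3β,4α-diol | O[C@H]1CC[C@]2(C)CC3(OCCO3)CC[C@H]2[C@]1(C)O | intermediate
26 | 3β,4α-dihydroxy-11,12,13-trinoreudesman-8-one | O[C@H]1CC[C@]2(C)CC(=O)CC[C@H]2[C@]1(C)O | intermediate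
27 | trilithium salt of 26 (3,4-dialkoxide, C7 enolate) | [Li+].[Li+].[Li+].[O-][C@H]1CC[C@]2(C)CC([O-])=CC[C@H]2[C@]1(C)[O-] | intermediate
28 | 3β,4α,11-trihydroxyeudesman-8-one (C7 epimers) | O[C@H]1CC[C@]2(C)CC(=O)C(C(C)(C)O)C[C@H]2[C@]1(C)O | intermediate
29 | 3β,4α-dihydroxyeudesm-7(11)-en-8-one | O[C@H]1CC[C@]2(C)CC(=O)C(=C(C)C)C[C@H]2[C@]1(C)O | intermediate
30 | angelic acid, (Z)-2-methylbut-2-enoic acid | C/C=C(/C)C(=O)O | starting material
31 | angelic 2,4,6-trichlorobenzoic anhydride | C/C=C(/C)C(=O)OC(=O)c1c(Cl)cc(Cl)cc1Cl | intermediate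
32 | 3β-angeloyloxy-4α-hydroxyeudesm-7(11)-en-8-one | C/C=C(/C)C(=O)O[C@H]1CC[C@]2(C)CC(=O)C(=C(C)C)C[C@H]2[C@]1(C)O | intermediate
33 | 3β-angeloyloxy-11-hydroperoxy-4α-hydroxyeudesm-6-en-8-one (CNP0161122.1) | C/C=C(/C)C(=O)O[C@H]1CC[C@]2(C)CC(=O)C(C(C)(C)OO)=C[C@H]2[C@]1(C)O | target

**Step count.** Total: 21 steps. Longest linear sequence: 21 steps (1 → 33); allene 8, 1,3-dithiane 19 and angelic acid 30 enter as purchased reagents.

**Steps most likely to fail**

Step 15. The second lithiation beside the lithium alkoxide may be slow. The dithiane addition may also revert on warming, or the alkoxide may attack the chloride to form a cyclic ether. The fallback uses known chemistry, sets out from 18 and comes back at 24; it sets C4 by the face of an osmylation instead of by acyclic addition. Ketone 18 is deprotonated at its acetyl methyl group with LiN(iPr)2 at −78 °C and the enolate is alkylated internally by the chloride on warming, so that the acetyl carbon becomes C3 and gives the ring A ketone F1. Kinetic enolisation toward C3 (LiN(iPr)2, −78 °C, which leaves C5 alone) and trapping with PhNTf2 gives the enol triflate F2. Coupling with MeMgBr under Fe(acac)3 catalysis brings in C15 and gives the alkene F3. OsO4 (cat.) with N-methylmorpholine N-oxide should add from the α face, away from the axial C10 methyl, to give the cis-diol F4 with the 4α-OH, 4β-CH3 pattern. Dess–Martin oxidation of its secondary hydroxyl then gives ketol 24.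

Step 5. Attack at C10 may not discriminate well between the two faces, head-to-tail addition may compete, and the β,γ-unsaturated ketone may react further under irradiation. The fallback sets out from 7 and comes back at 13. Copper-mediated conjugate addition of vinylmagnesium bromide (CuBr·SMe2, THF, −40 °C) to enone 7 should place the vinyl group on C10 anti to the C5 arm and give the vinyl ketone F5. Silyl-transfer ketalization as in step 7 gives the vinyl ketal F6. Hydroboration with 9-borabicyclo[3.3.1]nonane and oxidation (H2O2, NaOH) turns the vinyl group into the CH2CH2OH arm (C1–C2) of alcohol 13.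

Step 3. The lipase may discriminate poorly between enantiomers whose stereocentre lies one carbon away from the reacting hydroxyl. The fallback sets out from 5 and comes back at 6. Racemic 5 is esterified with (S)-O-methylmandelic acid (N,N'-dicyclohexylcarbodiimide, 4-dimethylaminopyridine, CH2Cl2). The two diastereomeric esters are separated by chromatography or crystallisation, and the ester of the (R)-alcohol, the mandelate F7, is cleaved with K2CO3 in methanol at 0 °C to return 6.

**Further compounds**

F1 | step 15 | 8,8-(ethylenedioxy)-11,12,13,15-tetranoreudesman-4-one | O=C1CCC[C@]2(C)CC3(OCCO3)CC[C@@H]12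
F2 | step 15 | 8,8-(ethylenedioxy)-11,12,13,15-tetranoreudesm-3-en-4-yl trifluoromethanesulfonate | FC(F)(F)S(=O)(=O)OC1=CCC[C@]2(C)CC3(OCCO3)CC[C@@H]12
F3 | step 15 | 8,8-(ethylenedioxy)-11,12,13-trinoreudesm-3-ene | CC1=CCC[C@]2(C)CC3(OCCO3)CC[C@@H]12
F4 | step 15 | 8,8-(ethylenedioxy)-11,12,13-trinoreudesmane-3α,4α-diol | O[C@@H]1CC[C@]2(C)CC3(OCCO3)CC[C@H]2[C@]1(C)O
F5 | step 5 | (3S,4R)-4-{[(tert-butyldimethylsilyl)oxy]methyl}-3-ethenyl-3-methylcyclohexan-1-one | C=C[C@]1(C)CC(=O)CC[C@H]1CO[Si](C)(C)C(C)(C)C
F6 | step 5 | tert-butyl{[(7S,8R)-7-ethenyl-7-methyl-1,4-dioxaspiro[4.5]decan-8-yl]methoxy}dimethylsilane | C=C[C@]1(C)CC2(OCCO2)CC[C@H]1CO[Si](C)(C)C(C)(C)C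
F7 | step 3 | [(R)-2-methyl-4-oxocyclohex-2-en-1-yl]methyl (S)-2-methoxy-2-phenylacetate | CO[C@H](C(=O)OC[C@@H]1CCC(=O)C=C1C)c1ccccc1
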